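**Analysis of the target**

The target 26 is a single γ-butyrolactone ring, O1–C2(=O)–C3–C4–C5H2. C4 carries the ring B 4-hydroxy-3-methoxybenzyl group through C7'H2, and C3 carries a secondary benzylic carbinol C7 bonded to ring A, also 4-hydroxy-3-methoxyphenyl. It has three contiguous stereocentres, C4 (R), C3 (S) and C7 (S). C3 and C4 are trans on the ring, and C7–OH is syn to the C3–C4 bond, as expected from hydride delivery to a C2/C7 chelate from the side of the C3 hydrogen. The C7 hydroxyl is benzylic and para to a phenol, so it ionises to a quinone methide in acid and is cleaved under hydrogenolysis. Together with the C2 carbonyl it forms an aldol unit that can undergo retro-aldol cleavage or dehydration in base. C3 is epimerisable, but its trans arrangement is the stable one. C4 is not acidic, so it must be set correctly and in the absolute sense when its bond is made. The difficulty is therefore absolute control at C4, relative control at C7, and a sequence that creates the C7 carbinol last. The feature used is that the backbone C2–C3–C4–C5 differs at its two ends only in oxidation level (C2 a carbonyl, C5 a CH2–O). A lactone with its carbonyl at the C5 end and a temporary stereocentre at the C2 end can direct both substituents and then be turned around. C2 to C5 of the target correspond to C2 to C5 of D-glutamic acid 1.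

**Retrosynthetic reasoning**

C7–O (functional group level only). The carbinol 26 is traced to the diphenolic keto lactone 25. A ketone at C7 lies 1,3 to the C2 carbonyl, so a chelating hydride source can fix the conformation and the existing C3 centre decides the face. No C–C bond is cut, and the most fragile group appears in the last step. The benzyl ethers of 24 are removed before this reduction, because the carbinol would not survive hydrogenolysis.

C7 carbonyl to thioacetal. The ketone 24 is traced to the dithiane 23. The thioacetal is inert to hydride, acid and chromium oxidants, and it shows that C7 was introduced as a nucleophilic carbon. This makes the C3–C7 bond a disconnection between an acyl anion equivalent and an electrophilic C3.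

Turning the lactone around. Lactone 23 is traced through lactol 22, hydroxy aldehyde 21 and triol 20 to diol 19 and then to lactone 18. In 18 the carbonyl sits at the future C5 and the future C2 is a ring CH–O carbon carrying an extra trityloxymethyl carbon. No skeletal bond of the target is cut. Forward, the sequence has to reduce the old carbonyl to C5H2–OH, cut off the extra carbon by glycol cleavage, and oxidise the resulting lactol. The gain is that the future C3 becomes the β-carbon and the future C4 the α-carbon of an unsaturated lactone.

C3–C7 and C4–C7' (the key disconnection). Lactone 18 is cut at both bonds to give butenolide 10, dithiane 13 and benzyl bromide 15. Cutting here uses the natural polarity of the butenolide (electrophilic β-carbon, nucleophilic α-carbon after addition). Both aryl units arrive in one operation, and the single stereocentre of 10 relays to both new centres. The forward reaction must add in 1,4 fashion, anti to the trityloxymethyl group, and then alkylate anti to the new dithianyl group.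

Butenolide 10. It is traced via selenide 8 to the saturated lactone 6, then to alcohol 5 and acid 4, and to D-glutamic acid 1. The D series is needed because the anti,anti relay from an R centre at the future C2 gives 4R in the target.

Aryl building blocks. Dithiane 13 comes from aldehyde 11 and dithiol 12. Bromide 15 comes from the same aldehyde 11 through alcohol 14. Both rings therefore share one protected starting material.

**Alternatives that were turned down**

Alternative 1: The disconnection is the lactone O1–C5 bond, followed later by the C7'–aryl bond. In the forward key step the oxetanyl acid A2 is treated with a Brønsted acid catalyst, chiral or achiral. The C2 carboxyl opens one of the two diastereotopic oxetane C–O bonds, closing the lactone, creating C4 and releasing C7'–OH in the hydroxymethyl lactone A1. In its favour, C7 is at the carbinol level from the start, no sulfur, selenium, mercury or chromium is used, and the linear sequence is probably shorter; on these points it is stronger than the chosen route. Against it, C4 depends on selecting between two CH2 groups that differ only through the neighbouring C3 centre, so substrate bias and catalyst may oppose each other. A2 also needs its own aldol with absolute and syn/anti control. The acid step exposes an electron-rich benzylic silyl ether at C7 to ionisation. Ring B must finally be attached by an sp3–sp2 coupling at a β-branched primary carbon next to a base-sensitive aldol lactone. The chosen strategy instead offers stereocontrol at C4 that follows from a simple facial argument, both aryl groups installed at once, and C7 kept as a robust thioacetal until the end.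

Alternative 2: The disconnection is the C3–C4 bond, made by oxidative coupling of two molecules of (E)-ferulic acid A3. A one-electron oxidant generates phenoxy radicals that join at C3–C4. Each carboxyl then adds to the quinone methide carbon of the other half, giving the cis-fused bislactone A4. This builds the whole skeleton without protecting groups in one step and fixes C3, C4 and C7 relative to each other through the bicycle. In step and atom economy it is clearly superior. Against it, radical coupling gives the racemate and several regioisomeric dimers, so a resolution and a modest yield must be accepted. Converting A4 requires hydrogenolysis of only one of two equivalent benzylic lactone C–O bonds, which risks double cleavage. It then requires reduction of the C5 lactone carbonyl next to a free C2 acid and relactonisation, all with the hydrogenolysis-prone C7–O bond present. The chosen strategy is longer but is enantioselective by design and distinguishes C2 from C5 unambiguously.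

Alternative 3: The disconnection is the C7–aryl bond. Methyl furan-2-carboxylate A5 is cyclopropanated with a diazoacetate ester under a chiral monovalent copper–bisoxazoline catalyst and ozonised to the cyclopropane carbaldehyde A6. In the key step the aryl titanium reagent A8 adds to the aldehyde. Aqueous base then removes the oxalate, the cyclopropanol opens by retro-aldol, and the C7 alkoxide lactonises onto the C5 ester to give lactone aldehyde A7. Its strength is catalytic asymmetric induction with C3 and C7 set early, which is more elegant than a stoichiometric chiral pool. Against it, A7 lacks ring B and has the lactone on the wrong oxygen. The aldehyde must be protected, C4 benzylated, C2 oxidised, C5 reduced and the ring re-formed on C5–O. This again requires differentiating two termini at similar oxidation levels, with an acyloxy or hydroxy group at the ionisable C7 throughout. The chosen strategy performs a single turn-around on intermediates in which C7 is a thioacetal and sets C4 in the same step as C3.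

Key step: step 9

Assumption: 4-benzyloxy-3-methoxybenzaldehyde 11 is taken as a purchasable starting material, and selenide 8 and lactol 22 are carried as epimer mixtures at a centre that the next step removes.

**Route**

Step 1
Reactants: 1 D-glutamic acid
Product: 4 (R)-5-oxotetrahydrofuran-2-carboxylic acid, via diazonium carboxylate 2 (not isolated), via α-lactone 3 (not isolated)
Conditions: NaNO2, aq HCl, 0 °C to rt
Reagents that add atoms: none
Why: Diazotisation of the α-amino acid; the α-carboxylate displaces N2 with inversion to give 3 and the γ-carboxyl opens it with a second inversion, so the stereocentre is retained overall (deaminative lactonisation).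

Step 2
Reactants: 4 (R)-5-oxotetrahydrofuran-2-carboxylic acid
Product: 5 (R)-5-(hydroxymethyl)dihydrofuran-2(3H)-one
Conditions: BH3·SMe2, THF, 0 °C to rt; MeOH quench
Reagents that add atoms: none
Why: Chemoselective borane reduction; a free carboxylic acid reacts through its acyloxyborane much faster than a lactone, and the stereocentre is not involved.

Step 3
Reactants: 5 (R)-5-(hydroxymethyl)dihydrofuran-2(3H)-one
Product: 6 (R)-5-(trityloxymethyl)dihydrofuran-2(3H)-one
Conditions: TrCl, pyridine, DMAP (cat.), rt
Reagents that add atoms: trityl chloride, ClC(c1ccccc1)(c1ccccc1)c1ccccc1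
Why: Tritylation of the primary alcohol through the trityl cation; the bulky ether later shields one face of the butenolide.

Step 4
Reactants: 6 (R)-5-(trityloxymethyl)dihydrofuran-2(3H)-one
Product: 8 (5R)-3-(phenylselanyl)-5-(trityloxymethyl)dihydrofuran-2(3H)-one (C3 epimers), via lithium enolate 7 (not isolated)
Conditions: LiN(iPr)2, THF, −78 °C; then PhSeBr, −78 °C
Reagents that add atoms: benzeneselenenyl bromide, Br[Se]c1ccccc1
Why: Kinetic lactone enolate formation and electrophilic α-selenenylation; the configuration at C3 does not matter because step 5 removes that centre.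

Step 5
Reactants: 8 (5R)-3-(phenylselanyl)-5-(trityloxymethyl)dihydrofuran-2(3H)-one
Product: 10 (R)-5-(trityloxymethyl)furan-2(5H)-one, via selenoxide 9 (not isolated)
Conditions: 30% H2O2, pyridine (cat.), CH2Cl2, 0 °C to rt
Reagents that add atoms: none
Why: Selenoxide syn-elimination; only the C4 hydrogens can be removed, so the double bond forms in conjugation, and the non-basic conditions leave the C5 stereocentre untouched.

Step 6
Reactants: 11 4-benzyloxy-3-methoxybenzaldehyde; 12 propane-1,3-dithiol
Product: 13 2-(4-benzyloxy-3-methoxyphenyl)-1,3-dithiane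
Conditions: BF3·OEt2 (cat.), CH2Cl2, 0 °C to rt
Reagents that add atoms: none
Why: Lewis acid-catalysed dithioacetalisation of an aromatic aldehyde, converting the future C7 into an acyl anion equivalent.

Step 7
Reactants: 11 4-benzyloxy-3-methoxybenzaldehyde
Product: 14 (4-benzyloxy-3-methoxyphenyl)methanol
Conditions: NaBH4, MeOH, 0 °C
Reagents that add atoms: none
Why: Borohydride reduction of an aldehyde to the primary benzylic alcohol.

Step 8
Reactants: 14 (4-benzyloxy-3-methoxyphenyl)methanol
Product: 15 4-benzyloxy-3-methoxybenzyl bromide
Conditions: PBr3, Et2O, 0 °C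
Reagents that add atoms: phosphorus tribromide, BrP(Br)Br
Why: Bromide displacement on the phosphite ester of a benzylic alcohol; the electron-rich bromide is reactive and should be used freshly prepared.

Step 9
Reactants: 13 2-(4-benzyloxy-3-methoxyphenyl)-1,3-dithiane; 10 (R)-5-(trityloxymethyl)furan-2(5H)-one; 15 4-benzyloxy-3-methoxybenzyl bromide
Product: 18 (3R,4R,5R)-3-(4-benzyloxy-3-methoxybenzyl)-4-[2-(4-benzyloxy-3-methoxyphenyl)-1,3-dithian-2-yl]-5-(trityloxymethyl)dihydrofuran-2(3H)-one, via lithiated dithiane 16 (not isolated), via lithium enolate 17 (not isolated)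
Conditions: n-BuLi, THF, −78 °C; 10, −78 °C; then 15, DMPU, −78 to −20 °C
Reagents that add atoms: none
Why: n-BuLi deprotonates 13 at the thioacetal carbon to give the sulfur- and aryl-stabilised carbanion 16, which adds in Michael fashion to the β-carbon of 10 and forms the C3–C7 bond and enolate 17. Enolate 17 is then C-alkylated by bromide 15 in an SN2 step that forms the C4–C7' bond. The closest known reaction type is the tandem conjugate addition–enolate alkylation of lithiated aryl dithioacetals on 5-substituted butenolides. No ring is closed in this step. The new centre at the β-carbon (future C3) is controlled by the trityloxymethyl group on C5, which blocks its own face so that the nucleophile enters anti. The new centre at the α-carbon (future C4) is controlled by the quaternary dithianyl group just installed, so the bromide approaches the enolate from the opposite face and the lactone is all-trans. The step needs 1,4- over 1,2-addition, which the delocalised hindered anion and the unhindered β-position favour, and C- over O-alkylation, which the soft benzylic bromide with DMPU favours. Because the pool centre is R, the relay gives the configuration that becomes 3S,4R in the target.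

Step 10
Reactants: 18 (3R,4R,5R)-3-(4-benzyloxy-3-methoxybenzyl)-4-[2-(4-benzyloxy-3-methoxyphenyl)-1,3-dithian-2-yl]-5-(trityloxymethyl)dihydrofuran-2(3H)-one
Product: 19 (2R,3R,4R)-2-(4-benzyloxy-3-methoxybenzyl)-3-[2-(4-benzyloxy-3-methoxyphenyl)-1,3-dithian-2-yl]-5-(trityloxy)pentane-1,4-diol
Conditions: LiAlH4, THF, 0 °C to rt
Reagents that add atoms: none
Why: Hydride reduction of the lactone to the 1,4-diol, which brings the old carbonyl to the C5H2–OH level; thioacetal, benzyl and trityl ethers are inert and no stereocentre is touched.

Step 11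
Reactants: 19 (2R,3R,4R)-2-(4-benzyloxy-3-methoxybenzyl)-3-[2-(4-benzyloxy-3-methoxyphenyl)-1,3-dithian-2-yl]-5-(trityloxy)pentane-1,4-diol
Product: 20 (2R,3R,4R)-4-(4-benzyloxy-3-methoxybenzyl)-3-[2-(4-benzyloxy-3-methoxyphenyl)-1,3-dithian-2-yl]pentane-1,2,5-triol
Conditions: p-TsOH·H2O (cat.), MeOH–CH2Cl2, rt
Reagents that add atoms: none
Why: Acid-catalysed solvolysis of the trityl ether with trapping of the trityl cation by methanol; the thioacetal and benzyl ethers tolerate catalytic sulfonic acid at room temperature.

Step 12
Reactants: 20 (2R,3R,4R)-4-(4-benzyloxy-3-methoxybenzyl)-3-[2-(4-benzyloxy-3-methoxyphenyl)-1,3-dithian-2-yl]pentane-1,2,5-triol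
Product: 22 (3R,4R)-4-(4-benzyloxy-3-methoxybenzyl)-3-[2-(4-benzyloxy-3-methoxyphenyl)-1,3-dithian-2-yl]tetrahydrofuran-2-ol (anomers), via hydroxy aldehyde 21 (not isolated)
Conditions: NaIO4 (1.05 equiv), t-BuOH–H2O, 0 °C, short reaction time
Reagents that add atoms: none
Why: Malaprade glycol cleavage through the cyclic periodate ester removes the exocyclic carbon and turns the former pool stereocentre into the aldehyde of 21, which the 4-hydroxyl traps as the five-membered lactol; limiting oxidant at 0 °C is meant to keep the slower sulfur oxidation of the hindered dithiane from competing.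

Step 13
Reactants: 22 (3R,4R)-4-(4-benzyloxy-3-methoxybenzyl)-3-[2-(4-benzyloxy-3-methoxyphenyl)-1,3-dithian-2-yl]tetrahydrofuran-2-ol
Product: 23 (3R,4R)-4-(4-benzyloxy-3-methoxybenzyl)-3-[2-(4-benzyloxy-3-methoxyphenyl)-1,3-dithian-2-yl]dihydrofuran-2(3H)-one
Conditions: CrO3·2C5H5N (Collins reagent), CH2Cl2, rt
Reagents that add atoms: none
Why: Lactol to lactone oxidation by hexavalent chromium under anhydrous pyridine-buffered conditions completes the carbonyl transposition; C3 is now α to the carbonyl, but its trans arrangement is the thermodynamically preferred one.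

Step 14
Reactants: 23 (3R,4R)-4-(4-benzyloxy-3-methoxybenzyl)-3-[2-(4-benzyloxy-3-methoxyphenyl)-1,3-dithian-2-yl]dihydrofuran-2(3H)-one
Product: 24 (3S,4R)-3-(4-benzyloxy-3-methoxybenzoyl)-4-(4-benzyloxy-3-methoxybenzyl)dihydrofuran-2(3H)-one
Conditions: HgO, BF3·OEt2, THF–H2O, rt
Reagents that add atoms: water, O
Why: Thiophilic hydrolysis of the dithioacetal assisted by divalent mercury unmasks the C7 ketone; the β-keto lactone can enolise at C3 but returns to the favoured 3,4-trans isomer, and C4 is not acidic.

Step 15
Reactants: 24 (3S,4R)-3-(4-benzyloxy-3-methoxybenzoyl)-4-(4-benzyloxy-3-methoxybenzyl)dihydrofuran-2(3H)-one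
Product: 25 (3S,4R)-3-(4-hydroxy-3-methoxybenzoyl)-4-(4-hydroxy-3-methoxybenzyl)dihydrofuran-2(3H)-one
Conditions: H2 (1 atm), 10% Pd/C, EtOAc, rt, monitored
Reagents that add atoms: none
Why: Hydrogenolysis of the two benzyl aryl ethers; it is done at the ketone stage because the later C7 carbinol would itself be hydrogenolysed, and the neutral solvent and low pressure limit reduction of the aryl ketone.

Step 16
Reactants: 25 (3S,4R)-3-(4-hydroxy-3-methoxybenzoyl)-4-(4-hydroxy-3-methoxybenzyl)dihydrofuran-2(3H)-one
Product: 26 (3S,4R)-3-[(S)-hydroxy(4-hydroxy-3-methoxyphenyl)methyl]-4-(4-hydroxy-3-methoxybenzyl)dihydrofuran-2(3H)-one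
Conditions: Zn(BH4)2 (excess), Et2O–THF, −20 to 0 °C; aq NH4Cl
Reagents that add atoms: none
Why: Chelation-controlled reduction of a 2-acyl lactone; divalent zinc bridges the C2 and C7 carbonyl oxygens, and hydride enters from the side of the C3 hydrogen, away from C4, which gives the syn 7S carbinol; excess reagent is needed because the phenols consume hydride.

**Compound list**

1 | D-glutamic acid | N[C@H](CCC(=O)O)C(=O)O | starting material
2 | (R)-3-carboxy-1-carboxylatopropane-1-diazonium | N#[N+][C@H](CCC(=O)O)C(=O)[O-] | intermediate
3 | (S)-3-(3-oxooxiran-2-yl)propanoic acid | O=C1O[C@H]1CCC(=O)O | intermediate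
4 | (R)-5-oxotetrahydrofuran-2-carboxylic acid | OC(=O)[C@H]1CCC(=O)O1 | intermediate
5 | (R)-5-(hydroxymethyl)dihydrofuran-2(3H)-one | OC[C@H]1CCC(=O)O1 | intermediate
6 | (R)-5-(trityloxymethyl)dihydrofuran-2(3H)-one | O=C1CC[C@H](COC(c2ccccc2)(c2ccccc2)c2ccccc2)O1 | intermediate
7 | lithium (R)-5-(trityloxymethyl)-4,5-dihydrofuran-2-olate | [Li]OC1=CC[C@H](COC(c2ccccc2)(c2ccccc2)c2ccccc2)O1 | intermediate
8 | (5R)-3-(phenylselanyl)-5-(trityloxymethyl)dihydrofuran-2(3H)-one, C3 epimers | O=C1O[C@@H](COC(c2ccccc2)(c2ccccc2)c2ccccc2)CC1[Se]c1ccccc1 | intermediate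
9 | (5R)-3-(phenylseleninyl)-5-(trityloxymethyl)dihydrofuran-2(3H)-one | O=C1O[C@@H](COC(c2ccccc2)(c2ccccc2)c2ccccc2)CC1[Se](=O)c1ccccc1 | intermediate
10 | (R)-5-(trityloxymethyl)furan-2(5H)-one | O=C1O[C@@H](COC(c2ccccc2)(c2ccccc2)c2ccccc2)C=C1 | intermediate
11 | 4-benzyloxy-3-methoxybenzaldehyde | COc1cc(C=O)ccc1OCc1ccccc1 | starting material
12 | propane-1,3-dithiol | SCCCS | starting material
13 | 2-(4-benzyloxy-3-methoxyphenyl)-1,3-dithiane | COc1cc(C2SCCCS2)ccc1OCc1ccccc1 | intermediate
14 | (4-benzyloxy-3-methoxyphenyl)methanol | COc1cc(CO)ccc1OCc1ccccc1 | intermediate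
15 | 4-benzyloxy-3-methoxybenzyl bromide | COc1cc(CBr)ccc1OCc1ccccc1 | intermediate
16 | 2-lithio-2-(4-benzyloxy-3-methoxyphenyl)-1,3-dithiane | COc1cc(C2([Li])SCCCS2)ccc1OCc1ccccc1 | intermediate
17 | lithium enolate of (4R,5R)-4-[2-(4-benzyloxy-3-methoxyphenyl)-1,3-dithian-2-yl]-5-(trityloxymethyl)dihydrofuran-2(3H)-one | [Li]OC1=C[C@@H](C2(c3ccc(OCc4ccccc4)c(OC)c3)SCCCS2)[C@H](COC(c2ccccc2)(c2ccccc2)c2ccccc2)O1 | intermediate
18 | (3R,4R,5R)-3-(4-benzyloxy-3-methoxybenzyl)-4-[2-(4-benzyloxy-3-methoxyphenyl)-1,3-dithian-2-yl]-5-(trityloxymethyl)dihydrofuran-2(3H)-one | COc1cc(C[C@H]2C(=O)O[C@@H](COC(c3ccccc3)(c3ccccc3)c3ccccc3)[C@@H]2C2(c3ccc(OCc4ccccc4)c(OC)c3)SCCCS2)ccc1OCc1ccccc1 | intermediate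
19 | (2R,3R,4R)-2-(4-benzyloxy-3-methoxybenzyl)-3-[2-(4-benzyloxy-3-methoxyphenyl)-1,3-dithian-2-yl]-5-(trityloxy)pentane-1,4-diol | COc1cc(C[C@@H](CO)[C@H]([C@@H](O)COC(c3ccccc3)(c3ccccc3)c3ccccc3)C2(c3ccc(OCc4ccccc4)c(OC)c3)SCCCS2)ccc1OCc1ccccc1 | intermediate
20 | (2R,3R,4R)-4-(4-benzyloxy-3-methoxybenzyl)-3-[2-(4-benzyloxy-3-methoxyphenyl)-1,3-dithian-2-yl]pentane-1,2,5-triol | COc1cc(C[C@@H](CO)[C@H]([C@@H](O)CO)C2(c3ccc(OCc4ccccc4)c(OC)c3)SCCCS2)ccc1OCc1ccccc1 | intermediate
21 | (2R,3R)-4-(4-benzyloxy-3-methoxyphenyl)-2-[2-(4-benzyloxy-3-methoxyphenyl)-1,3-dithian-2-yl]-3-(hydroxymethyl)butanal | COc1cc(C[C@@H](CO)[C@H](C=O)C2(c3ccc(OCc4ccccc4)c(OC)c3)SCCCS2)ccc1OCc1ccccc1 | intermediate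
22 | (3R,4R)-4-(4-benzyloxy-3-methoxybenzyl)-3-[2-(4-benzyloxy-3-methoxyphenyl)-1,3-dithian-2-yl]tetrahydrofuran-2-ol, anomers | COc1cc(C[C@H]2COC(O)[C@@H]2C2(c3ccc(OCc4ccccc4)c(OC)c3)SCCCS2)ccc1OCc1ccccc1 | intermediate
23 | (3R,4R)-4-(4-benzyloxy-3-methoxybenzyl)-3-[2-(4-benzyloxy-3-methoxyphenyl)-1,3-dithian-2-yl]dihydrofuran-2(3H)-one | COc1cc(C[C@H]2COC(=O)[C@@H]2C2(c3ccc(OCc4ccccc4)c(OC)c3)SCCCS2)ccc1OCc1ccccc1 | intermediate
24 | (3S,4R)-3-(4-benzyloxy-3-methoxybenzoyl)-4-(4-benzyloxy-3-methoxybenzyl)dihydrofuran-2(3H)-one | COc1cc(C[C@H]2COC(=O)[C@@H]2C(=O)c2ccc(OCc3ccccc3)c(OC)c2)ccc1OCc1ccccc1 | intermediate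
25 | (3S,4R)-3-(4-hydroxy-3-methoxybenzoyl)-4-(4-hydroxy-3-methoxybenzyl)dihydrofuran-2(3H)-one | COc1cc(C[C@H]2COC(=O)[C@@H]2C(=O)c2ccc(O)c(OC)c2)ccc1O | intermediate
26 | (3S,4R)-3-[(S)-hydroxy(4-hydroxy-3-methoxyphenyl)methyl]-4-(4-hydroxy-3-methoxybenzyl)dihydrofuran-2(3H)-one | COc1cc(C[C@H]2COC(=O)[C@@H]2[C@H](O)c2ccc(O)c(OC)c2)ccc1O | target

**Step count and risks**

Total: 16 steps. Longest linear sequence: 13 steps (steps 1 to 5, then 9 to 16).

Step 9 (key step). The likely failures are proton transfer instead of addition (deprotonation of the butenolide at C5, which would erase the stereocentre), some attack at the carbonyl, and slow or incomplete alkylation of the hindered enolate with proton exchange between enolate and product. Fallback: separate the two bond formations. Starting from 13 and 10, the anion 16 is added to 10 and the enolate is quenched with aqueous NH4Cl. This gives the conjugate adduct (4R,5R)-4-[2-(4-benzyloxy-3-methoxyphenyl)-1,3-dithian-2-yl]-5-(trityloxymethyl)dihydrofuran-2(3H)-one F1, which is purified. Its enolate is then regenerated with LiN(SiMe3)2 in THF–DMPU at −78 °C and alkylated with 15, returning to the route at 18. The anti preference of the alkylation is unchanged because the same dithianyl group directs it.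

Step 12. Periodate may oxidise a dithiane sulfur while it cleaves the glycol, giving sulfoxides that complicate steps 13 and 14. Fallback: remove the sulfur before any periodate is used.
- From 18, the thioacetal is hydrolysed with Hg(ClO4)2 and CaCO3 in aqueous THF to give the keto lactone (3R,4R,5R)-4-(4-benzyloxy-3-methoxybenzoyl)-3-(4-benzyloxy-3-methoxybenzyl)-5-(trityloxymethyl)dihydrofuran-2(3H)-one F2.
- The trityl ether is cleaved with catalytic p-TsOH in MeOH while no benzylic alcohol is yet present, giving the hydroxy keto lactone F3.
- LiAlH4 reduces lactone and ketone together to the tetraol F4, as a mixture at the carbinol carbon.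
- NaIO4 cleaves the terminal glycol and gives the hydroxy lactol F5.
- Excess Dess–Martin periodinane oxidises the lactol and the benzylic alcohol in one operation, returning to the route at 24.

The carbinol mixture does not matter because that carbon is reoxidised.

Step 15. Residual sulfur or mercury may poison the catalyst, and prolonged exposure may reduce the aryl ketone or cleave the C7–O bond. Fallback: a non-reductive Lewis acid debenzylation of 24 with BCl3 and pentamethylbenzene in CH2Cl2 at −78 °C. The arene traps the benzyl cation and the ketone and lactone are untouched. This leads directly to 25, and no new compound arises (F0).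

Step 16. The two phenols are converted to zinc phenoxides, which may weaken chelation or slow the reduction of the para-oxygenated aryl ketone and so lower facial selectivity. The product may also undergo retro-aldol cleavage on a basic work-up. Fallback: restore an aprotic substrate. From 25, both phenols are silylated with TBSCl and imidazole to give the bis-silyl keto lactone (3S,4R)-3-[4-(tert-butyldimethylsilyloxy)-3-methoxybenzoyl]-4-[4-(tert-butyldimethylsilyloxy)-3-methoxybenzyl]dihydrofuran-2(3H)-one F6. Reduction with Zn(BH4)2 then gives the bis-silyl carbinol F7. The aryl silyl ethers are removed with tetrabutylammonium fluoride buffered with acetic acid at 0 °C, returning to the route at 26.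

**Further compounds**

F1 | step 9 | (4R,5R)-4-[2-(4-benzyloxy-3-methoxyphenyl)-1,3-dithian-2-yl]-5-(trityloxymethyl)dihydrofuran-2(3H)-one | O=C1C[C@@H](C2(c3ccc(OCc4ccccc4)c(OC)c3)SCCCS2)[C@H](COC(c2ccccc2)(c2ccccc2)c2ccccc2)O1
F2 | step 12 | (3R,4R,5R)-4-(4-benzyloxy-3-methoxybenzoyl)-3-(4-benzyloxy-3-methoxybenzyl)-5-(trityloxymethyl)dihydrofuran-2(3H)-one | COc1cc(C[C@H]2C(=O)O[C@@H](COC(c3ccccc3)(c3ccccc3)c3ccccc3)[C@@H]2C(=O)c2ccc(OCc3ccccc3)c(OC)c2)ccc1OCc1ccccc1
F3 | step 12 | 4-(4-benzyloxy-3-methoxybenzoyl)-3-(4-benzyloxy-3-methoxybenzyl)-5-(hydroxymethyl)dihydrofuran-2(3H)-one, all-trans, ring centres as in 18 | COc1cc(C[C@H]2C(=O)O[C@@H](CO)[C@@H]2C(=O)c2ccc(OCc3ccccc3)c(OC)c2)ccc1OCc1ccccc1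
F4 | step 12 | 4-(4-benzyloxy-3-methoxybenzyl)-3-[(4-benzyloxy-3-methoxyphenyl)(hydroxy)methyl]pentane-1,2,5-triol, backbone centres as in 20, carbinol epimers | COc1cc(C[C@@H](CO)[C@H]([C@@H](O)CO)C(O)c2ccc(OCc3ccccc3)c(OC)c2)ccc1OCc1ccccc1
F5 | step 12 | 4-(4-benzyloxy-3-methoxybenzyl)-3-[(4-benzyloxy-3-methoxyphenyl)(hydroxy)methyl]tetrahydrofuran-2-ol, ring centres as in 22, carbinol epimers and anomers | COc1cc(C[C@H]2COC(O)[C@@H]2C(O)c2ccc(OCc3ccccc3)c(OC)c2)ccc1OCc1ccccc1
F0 | step 15 | none | none
F6 | step 16 | (3S,4R)-3-[4-(tert-butyldimethylsilyloxy)-3-methoxybenzoyl]-4-[4-(tert-butyldimethylsilyloxy)-3-methoxybenzyl]dihydrofuran-2(3H)-one | COc1cc(C[C@H]2COC(=O)[C@@H]2C(=O)c2ccc(O[Si](C)(C)C(C)(C)C)c(OC)c2)ccc1O[Si](C)(C)C(C)(C)C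
F7 | step 16 | (3S,4R)-3-[(S)-hydroxy(4-(tert-butyldimethylsilyloxy)-3-methoxyphenyl)methyl]-4-[4-(tert-butyldimethylsilyloxy)-3-methoxybenzyl]dihydrofuran-2(3H)-one | COc1cc(C[C@H]2COC(=O)[C@@H]2[C@H](O)c2ccc(O[Si](C)(C)C(C)(C)C)c(OC)c2)ccc1O[Si](C)(C)C(C)(C)C
A1 | alternative 1 | 3,4-trans 4-(hydroxymethyl)-3-[(S)-(tert-butyldimethylsilyloxy)(4-(tert-butyldimethylsilyloxy)-3-methoxyphenyl)methyl]dihydrofuran-2(3H)-one | OC[C@H]1COC(=O)[C@@H]1[C@H](O[Si](C)(C)C(C)(C)C)c1ccc(O[Si](C)(C)C(C)(C)C)c(OC)c1
A2 | alternative 1 | 3-(tert-butyldimethylsilyloxy)-3-[4-(tert-butyldimethylsilyloxy)-3-methoxyphenyl]-2-(oxetan-3-yl)propanoic acid, configured at C3 and C7 as in the target | OC(=O)[C@@H](C1COC1)[C@H](O[Si](C)(C)C(C)(C)C)c1ccc(O[Si](C)(C)C(C)(C)C)c(OC)c1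
A3 | alternative 2 | (E)-ferulic acid | COc1cc(/C=C/C(=O)O)ccc1O
A4 | alternative 2 | 2,6-bis(4-hydroxy-3-methoxyphenyl)-3,7-dioxabicyclo[3.3.0]octane-4,8-dione, needed enantiomer | O=C1O[C@H](c3ccc(O)c(OC)c3)[C@@H]2[C@H]1[C@@H](c1ccc(O)c(OC)c1)OC2=O
A5 | alternative 3 | methyl furan-2-carboxylate | COC(=O)c1ccco1
A6 | alternative 3 | ethyl 2-formyl-3-(methoxyoxalyloxy)cyclopropane-1-carboxylate, formyl and oxalyloxy cis, ester trans | O=C[C@@H]1[C@@H](C(=O)OCC)[C@@H]1OC(=O)C(=O)OC
A7 | alternative 3 | trans 2-(4-allyloxy-3-methoxyphenyl)-5-oxotetrahydrofuran-3-carbaldehyde | O=C[C@H]1CC(=O)O[C@@H]1c1ccc(OCC=C)c(OC)c1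
A8 | alternative 3 | (4-allyloxy-3-methoxyphenyl)titanium triisopropoxide | COc1cc([Ti](OC(C)C)(OC(C)C)OC(C)C)ccc1OCC=C
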